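**Plan**

1. Retrosynthesis: the C8–C1′ prenyl bond is cut first (coupling at the one free arene carbon), and the side-chain acid is traced back to a silyl-protected primary alcohol.
2. Ring A (C4a, C5, C6, C7, C8, C8a) is then cut at C5–C6, C7–C8, C4a–C5 and C8–C8a. Its pattern C5–OH, C6–alkyl, C7–OMe, C8–H on the C4a=C8a enol-ether bond of ring B is what a vinylketene (ketene carbon → C5–OH, vinyl unit = C4a=C8a) and a methoxyalkyne (→ C6 with the side chain, C7 with OMe) deliver.
3. Forward: ring B (O1, C2, C3, C4, C4a, C8a) is built first as a 6-diazoacetyl-2,3-dihydro-4H-pyran-4-one; ring A is grown onto it in one operation with the chiral methoxyalkyne; iodination, prenyl coupling and side-chain oxidation finish the synthesis.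
4. Stereochemistry: C2 comes from ethyl (S)-3-hydroxybutanoate and C3 from its anti-selective Fráter–Seebach methylation (anti = 2,3-trans, 2S,3S). The side-chain centre (R) comes from catalytic desymmetrisation of 3-propylglutaric anhydride. No later step creates or inverts a stereocentre.

Key step: step 16

Assumption: the dihydroquinine-derived catalyst is taken to give the (R)-hemiester 15, by analogy with other 3-alkylglutaric anhydrides; if the sense of induction is opposite, the dihydroquinidine-derived pseudoenantiomer (DHQD)2AQN is used and nothing else changes.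

**Route**

Step 1
Reactants: 1 ethyl (S)-3-hydroxybutanoate
Product: 2 ethyl (2S,3S)-3-hydroxy-2-methylbutanoate
Conditions: LiN(i-Pr)2 (2.2 equiv), THF, −50 → −15 °C; MeI, −15 → 0 °C
Reagents that add atoms: iodomethane, CI
Why: Fráter–Seebach alkylation, in which the chelated lithium alkoxide–enolate dianion is methylated on the face away from the C3 methyl group, so the new C2 centre is set anti to the carbinol centre by 1,2-induction (2S,3S).

Step 2
Reactants: 2 ethyl (2S,3S)-3-hydroxy-2-methylbutanoate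
Product: 3 ethyl (2S,3S)-2-methyl-3-(triethylsilyloxy)butanoate
Conditions: Et3SiCl, imidazole, CH2Cl2, 0 °C → rt
Reagents that add atoms: chlorotriethylsilane, CC[Si](Cl)(CC)CC
Why: Standard silylation of a secondary alcohol, giving a triethylsilyl ether that masks the hydroxyl during the organomagnesium and enolate steps and is later removed by the same acid that closes ring B.

Step 3
Reactants: 3 ethyl (2S,3S)-2-methyl-3-(triethylsilyloxy)butanoate
Product: 4 (2S,3S)-N-methoxy-N,2-dimethyl-3-(triethylsilyloxy)butanamide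
Conditions: MeNH(OMe)·HCl, i-PrMgCl, THF, −20 → 0 °C
Reagents that add atoms: N,O-dimethylhydroxylamine hydrochloride, CNOC.Cl
Why: Weinreb amide formation by aminolysis of the ester with the chloromagnesium amide of N,O-dimethylhydroxylamine, a non-enolising method that should leave the α-centre intact.

Step 4
Reactants: 4 (2S,3S)-N-methoxy-N,2-dimethyl-3-(triethylsilyloxy)butanamide
Product: 5 (3S,4S)-3-methyl-4-(triethylsilyloxy)pentan-2-one
Conditions: MeMgBr, THF, 0 °C
Reagents that add atoms: methylmagnesium bromide, C[Mg]Br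
Why: Weinreb ketone synthesis, in which the chelated tetrahedral adduct persists until work-up, so only one methyl group adds and the α-stereocentre is never exposed as an enolisable ketone to the base.

Step 5
Reactants: 5 (3S,4S)-3-methyl-4-(triethylsilyloxy)pentan-2-one; 6 di-tert-butyl oxalate
Product: 7 tert-butyl (5S,6S)-5-methyl-2,4-dioxo-6-(triethylsilyloxy)heptanoate
Conditions: LiN(SiMe3)2 (1.1 equiv), THF, −78 °C; then 6, −78 °C → rt
Reagents that add atoms: none
Why: Crossed Claisen condensation, in which kinetic deprotonation takes the methyl group rather than the hindered methine, the enolate is acylated by the non-enolisable oxalate, and the released tert-butoxide deprotonates the diketo ester to drive the reaction.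

Step 6
Reactants: 7 tert-butyl (5S,6S)-5-methyl-2,4-dioxo-6-(triethylsilyloxy)heptanoate
Product: 10 (2S,3S)-2,3-dimethyl-4-oxo-3,4-dihydro-2H-pyran-6-carboxylic acid, via hydroxy diketo ester 8 (not isolated), via tert-butyl pyranone ester 9 (not isolated)
Conditions: CF3CO2H/CH2Cl2 (1:2), H2O (2 equiv), 0 °C → rt
Reagents that add atoms: none
Why: Acid-mediated cyclodehydration of a δ-hydroxy-β-diketone to a 2,3-dihydro-4H-pyran-4-one (silyl ether cleavage, 6-exo-trig hemiketalisation of the freed hydroxyl onto the C2 keto group, dehydration) followed by acidolysis of the tert-butyl ester, so that no base meets the epimerisable C3 centre.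

Step 7
Reactants: 10 (2S,3S)-2,3-dimethyl-4-oxo-3,4-dihydro-2H-pyran-6-carboxylic acid
Product: 12 2-diazo-1-[(2S,3S)-2,3-dimethyl-4-oxo-3,4-dihydro-2H-pyran-6-yl]ethan-1-one, via acid chloride 11 (not isolated)
Conditions: (COCl)2, DMF (cat.), CH2Cl2, 0 °C → rt; evaporate; CH2N2 (1.3 equiv), Et3N (1.1 equiv), Et2O/THF, −10 → 0 °C
Reagents that add atoms: diazomethane, C=[N+]=[N-]; oxalyl chloride, ClC(=O)C(=O)Cl (its chlorine stays only in 11)
Why: Acylation of diazomethane by an acid chloride (first stage of the Arndt–Eistert sequence), with triethylamine as HCl scavenger because 11 has no α-hydrogen, so that only a small excess of diazomethane is present and dipolar addition to the alkoxy-deactivated enone is limited.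

Step 8
Reactants: 13 3-propylglutaric acid
Product: 14 4-propyloxane-2,6-dione (3-propylglutaric anhydride)
Conditions: Ac2O, reflux; distil off AcOH and Ac2O
Reagents that add atoms: none
Why: Cyclodehydration of a glutaric acid to its six-membered cyclic anhydride by anhydride exchange with acetic anhydride.

Step 9
Reactants: 14 4-propyloxane-2,6-dione
Product: 15 (3R)-3-(2-methoxy-2-oxoethyl)hexanoic acid
Conditions: MeOH (10 equiv), (DHQ)2AQN [hydroquinine anthraquinone-1,4-diyl diether] (0.1–0.3 equiv), Et2O, −40 °C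
Reagents that add atoms: methanol, CO
Why: Enantioselective alcoholysis (desymmetrisation) of a prochiral 3-substituted glutaric anhydride under general-base catalysis by the bis-cinchona alkaloid, which directs methanol to one of the two enantiotopic carbonyl groups and so fixes C3 as R, with the option of raising the enantiomeric purity by crystallising a 1-phenylethylammonium salt of 15.

Step 10
Reactants: 15 (3R)-3-(2-methoxy-2-oxoethyl)hexanoic acid
Product: 16 methyl (3R)-3-(2-hydroxyethyl)hexanoate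
Conditions: BH3·SMe2, THF, −10 → 20 °C; MeOH, then aqueous work-up
Reagents that add atoms: none
Why: Chemoselective borane reduction of the carboxylic acid (through its acyloxyborane) in the presence of the methyl ester, the crude hydroxy ester being silylated at once to forestall lactonisation.

Step 11
Reactants: 16 methyl (3R)-3-(2-hydroxyethyl)hexanoate
Product: 17 methyl (3R)-3-[2-(tert-butyldiphenylsilyloxy)ethyl]hexanoate
Conditions: t-BuPh2SiCl, imidazole, DMF, 0 °C → rt
Reagents that add atoms: tert-butyl(chloro)diphenylsilane, CC(C)(C)[Si](Cl)(c1ccccc1)c1ccccc1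
Why: Silylation of the primary alcohol with a tert-butyldiphenylsilyl group, chosen because it should outlast the acidic acetalisation, the bromination and the strong base that follow.

Step 12
Reactants: 17 methyl (3R)-3-[2-(tert-butyldiphenylsilyloxy)ethyl]hexanoate
Product: 18 (3R)-3-[2-(tert-butyldiphenylsilyloxy)ethyl]hexanal
Conditions: i-Bu2AlH (1.05 equiv), CH2Cl2, −78 °C; aq potassium sodium tartrate
Reagents that add atoms: none
Why: Partial hydride reduction of a methyl ester to the aldehyde, the tetrahedral aluminium hemiacetal being stable at −78 °C until work-up.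

Step 13
Reactants: 18 (3R)-3-[2-(tert-butyldiphenylsilyloxy)ethyl]hexanal
Product: 20 tert-butyl{[(3R)-3-(2-methoxyethenyl)hexyl]oxy}diphenylsilane (E/Z mixture), via dimethyl acetal 19 (not isolated)
Conditions: HC(OMe)3, PPTS (cat.), MeOH, rt; evaporate; Me3SiOTf, i-Pr2NEt, CH2Cl2, −20 °C → rt
Reagents that add atoms: trimethyl orthoformate, COC(OC)OC
Why: Acid-catalysed acetalisation followed by the silyl-triflate/amine acetal-to-enol-ether elimination (ionisation to the oxocarbenium ion and deprotonation by the hindered amine), which does not involve the adjacent methine stereocentre.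

Step 14
Reactants: 20 tert-butyl{[(3R)-3-(2-methoxyethenyl)hexyl]oxy}diphenylsilane
Product: 22 {[(3R)-3-(1-bromo-2-methoxyethenyl)hexyl]oxy}(tert-butyl)diphenylsilane, via dibromo ether 21 (not isolated)
Conditions: Br2 (1.0 equiv), CH2Cl2, −78 °C; then i-Pr2NEt, −78 °C → rt
Reagents that add atoms: bromine, BrBr
Why: Electrophilic bromine addition to the enol ether followed by dehydrobromination through the labile α-bromo ether (oxocarbenium ion), which loses the proton on the bromine-bearing carbon and so should give the 2-bromo enol ether regioselectively without touching the neighbouring methine.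

Step 15
Reactants: 22 {[(3R)-3-(1-bromo-2-methoxyethenyl)hexyl]oxy}(tert-butyl)diphenylsilane
Product: 23 tert-butyl{[(3R)-3-(methoxyethynyl)hexyl]oxy}diphenylsilane
Conditions: LiN(i-Pr)2 (2.5 equiv), THF, −78 → −20 °C; pH 7 buffer; chromatography on Et3N-deactivated silica
Reagents that add atoms: none
Why: Base-induced dehydrobromination of a 2-bromo enol ether, the classical route to 1-alkoxyalkynes, in which the vinylic hydrogen next to oxygen is removed and bromide leaves, both geometric isomers converging on the alkyne while the propargylic methine is too weakly acidic to be deprotonated at low temperature.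

Step 16
Reactants: 12 2-diazo-1-[(2S,3S)-2,3-dimethyl-4-oxo-3,4-dihydro-2H-pyran-6-yl]ethan-1-one; 23 tert-butyl{[(3R)-3-(methoxyethynyl)hexyl]oxy}diphenylsilane
Product: 28 (2S,3S)-6-[(3R)-1-(tert-butyldiphenylsilyloxy)hexan-3-yl]-5-hydroxy-7-methoxy-2,3-dimethylchroman-4-one, via vinylketene 24 (not isolated), via vinylcyclobutenone 25 (not isolated), via dienylketene 26 (not isolated), via cyclohexadienone 27 (not isolated)
Conditions: 12 (1.3 equiv), 23 (1.0 equiv), ClCH2CH2Cl (degassed), hν (254 nm, quartz), rt; then 80 °C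
Reagents that add atoms: none
Why: Light expels dinitrogen from 12 and the pyranonyl group shifts from the carbonyl carbon to the carbene carbon (Wolff rearrangement, forming C8–C8a) to give vinylketene 24, whose ketene carbon is attacked by the side-chain-bearing carbon of ynol ether 23 in a [2+2] cycloaddition (C5–C6 and C7–C8) that gives vinylcyclobutenone 25. Heating completes the 4π electrocyclic opening of 25 to dienylketene 26, and ring A then closes by thermal 6π electrocyclisation between the ketene carbon and the former pyranone C5 (C4a–C5, six-membered carbocycle), after which dienone 27 enolises to the C5 phenol. The closest known reaction type is the Danheiser benzannulation in its photochemical Wolff variant, which is established for α,β-unsaturated diazomethyl ketones with alkoxy- and silyloxyalkynes. No stereocentre is created, since the sp3 centres of 25 and 27 vanish on aromatisation, and C2, C3 and the side-chain centre are spectators under neutral, non-enolising conditions. The step needs regioselectivity in the [2+2] addition, which the polarisation of the ynol ether secures (its oxygen-free carbon bonds to the electrophilic ketene carbon, so the side chain ends at C6 beside the new C5–OH and the methoxy group at C7), and chemoselectivity for the ketene over the ring B enone, which the much higher electrophilicity of the ketene and irradiation at a wavelength absorbed mainly by the diazo ketone should provide.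

Step 17
Reactants: 28 (2S,3S)-6-[(3R)-1-(tert-butyldiphenylsilyloxy)hexan-3-yl]-5-hydroxy-7-methoxy-2,3-dimethylchroman-4-one
Product: 29 (2S,3S)-6-[(3R)-1-(tert-butyldiphenylsilyloxy)hexan-3-yl]-5-hydroxy-8-iodo-7-methoxy-2,3-dimethylchroman-4-one
Conditions: N-iodosuccinimide (1.05 equiv), CH2Cl2, 0 °C → rt, dark
Reagents that add atoms: N-iodosuccinimide, O=C1CCC(=O)N1I
Why: Electrophilic aromatic iodination at C8, the only unsubstituted ring carbon, which is activated by the para C5 hydroxyl and the two ortho oxygen substituents.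

Step 18
Reactants: 29 (2S,3S)-6-[(3R)-1-(tert-butyldiphenylsilyloxy)hexan-3-yl]-5-hydroxy-8-iodo-7-methoxy-2,3-dimethylchroman-4-one
Product: 30 (2S,3S)-6-[(3R)-1-(tert-butyldiphenylsilyloxy)hexan-3-yl]-5-hydroxy-7-methoxy-2,3-dimethyl-8-(3-methylbut-2-en-1-yl)chroman-4-one
Conditions: Bu3SnCH2CH=CMe2 (2 equiv), Pd(PPh3)4 (10 mol %), DMF, 90 °C
Reagents that add atoms: tributyl(3-methylbut-2-en-1-yl)stannane, CCCC[Sn](CCCC)(CCCC)CC=C(C)C
Why: Stille coupling, in which zerovalent palladium inserts into the C8–I bond, the allyl group is transferred from tin, and reductive elimination at the unsubstituted allyl terminus (favoured for a hindered aryl group) should give the linear prenyl arene under neutral conditions that spare the phenol and the chromanone.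

Step 19
Reactants: 30 (2S,3S)-6-[(3R)-1-(tert-butyldiphenylsilyloxy)hexan-3-yl]-5-hydroxy-7-methoxy-2,3-dimethyl-8-(3-methylbut-2-en-1-yl)chroman-4-one
Product: 31 (2S,3S)-5-hydroxy-6-[(3R)-1-hydroxyhexan-3-yl]-7-methoxy-2,3-dimethyl-8-(3-methylbut-2-en-1-yl)chroman-4-one
Conditions: HF·pyridine, pyridine, THF, 0 °C → rt
Reagents that add atoms: none
Why: Fluoride-mediated cleavage of the primary silyl ether under buffered, weakly acidic conditions that avoid base-promoted epimerisation or ring opening of the chromanone.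

Step 20
Reactants: 31 (2S,3S)-5-hydroxy-6-[(3R)-1-hydroxyhexan-3-yl]-7-methoxy-2,3-dimethyl-8-(3-methylbut-2-en-1-yl)chroman-4-one
Product: 32 (3R)-3-[(2S,3S)-5-hydroxy-7-methoxy-2,3-dimethyl-8-(3-methylbut-2-en-1-yl)-4-oxochroman-6-yl]hexanal
Conditions: Dess–Martin periodinane (1.3 equiv), CH2Cl2, 0 °C → rt
Reagents that add atoms: none
Why: Dess–Martin oxidation of the primary alcohol to the aldehyde under neutral conditions, towards which the hydrogen-bonded C5 phenol on a fully substituted ring and the trisubstituted alkene are expected to be inert.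

Step 21
Reactants: 32 (3R)-3-[(2S,3S)-5-hydroxy-7-methoxy-2,3-dimethyl-8-(3-methylbut-2-en-1-yl)-4-oxochroman-6-yl]hexanal
Product: 33 (3R)-3-[(2S,3S)-5-hydroxy-7-methoxy-2,3-dimethyl-8-(3-methylbut-2-en-1-yl)-4-oxochroman-6-yl]hexanoic acid
Conditions: NaClO2, NaH2PO4, 2-methylbut-2-ene (large excess), t-BuOH/H2O, 0 °C → rt
Reagents that add atoms: sodium chlorite, [Na+].[O-]Cl=O
Why: Pinnick oxidation of the aldehyde to the carboxylic acid, with a large excess of 2-methylbut-2-ene to scavenge hypochlorous acid and so protect the prenyl double bond and the phenol.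

**Compound list**

1 | ethyl (S)-3-hydroxybutanoate | C[C@H](O)CC(=O)OCC | starting material
2 | ethyl (2S,3S)-3-hydroxy-2-methylbutanoate | C[C@H](O)[C@H](C)C(=O)OCC | intermediate
3 | ethyl (2S,3S)-2-methyl-3-(triethylsilyloxy)butanoate | C[C@H](O[Si](CC)(CC)CC)[C@H](C)C(=O)OCC | intermediate
4 | (2S,3S)-N-methoxy-N,2-dimethyl-3-(triethylsilyloxy)butanamide | C[C@H](O[Si](CC)(CC)CC)[C@H](C)C(=O)N(C)OC | intermediate
5 | (3S,4S)-3-methyl-4-(triethylsilyloxy)pentan-2-one | C[C@H](O[Si](CC)(CC)CC)[C@H](C)C(C)=O | intermediate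
6 | di-tert-butyl oxalate | CC(C)(C)OC(=O)C(=O)OC(C)(C)C | starting material
7 | tert-butyl (5S,6S)-5-methyl-2,4-dioxo-6-(triethylsilyloxy)heptanoate | C[C@H](O[Si](CC)(CC)CC)[C@H](C)C(=O)CC(=O)C(=O)OC(C)(C)C | intermediate
8 | tert-butyl (5S,6S)-6-hydroxy-5-methyl-2,4-dioxoheptanoate (not isolated) | C[C@H](O)[C@H](C)C(=O)CC(=O)C(=O)OC(C)(C)C | intermediate
9 | tert-butyl (2S,3S)-2,3-dimethyl-4-oxo-3,4-dihydro-2H-pyran-6-carboxylate (not isolated) | CC(C)(C)OC(=O)C1=CC(=O)[C@@H](C)[C@H](C)O1 | intermediate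
10 | (2S,3S)-2,3-dimethyl-4-oxo-3,4-dihydro-2H-pyran-6-carboxylic acid | OC(=O)C1=CC(=O)[C@@H](C)[C@H](C)O1 | intermediate
11 | (2S,3S)-2,3-dimethyl-4-oxo-3,4-dihydro-2H-pyran-6-carbonyl chloride (not isolated) | ClC(=O)C1=CC(=O)[C@@H](C)[C@H](C)O1 | intermediate
12 | 2-diazo-1-[(2S,3S)-2,3-dimethyl-4-oxo-3,4-dihydro-2H-pyran-6-yl]ethan-1-one | [N-]=[N+]=CC(=O)C1=CC(=O)[C@@H](C)[C@H](C)O1 | intermediate
13 | 3-propylglutaric acid | CCCC(CC(=O)O)CC(=O)O | starting material
14 | 4-propyloxane-2,6-dione (3-propylglutaric anhydride) | CCCC1CC(=O)OC(=O)C1 | intermediate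
15 | (3R)-3-(2-methoxy-2-oxoethyl)hexanoic acid | CCC[C@H](CC(=O)O)CC(=O)OC | intermediate
16 | methyl (3R)-3-(2-hydroxyethyl)hexanoate | CCC[C@H](CCO)CC(=O)OC | intermediate
17 | methyl (3R)-3-[2-(tert-butyldiphenylsilyloxy)ethyl]hexanoate | CCC[C@H](CCO[Si](c1ccccc1)(c2ccccc2)C(C)(C)C)CC(=O)OC | intermediate
18 | (3R)-3-[2-(tert-butyldiphenylsilyloxy)ethyl]hexanal | CCC[C@H](CCO[Si](c1ccccc1)(c2ccccc2)C(C)(C)C)CC=O | intermediate
19 | tert-butyl{[(3R)-3-(2,2-dimethoxyethyl)hexyl]oxy}diphenylsilane (not isolated) | CCC[C@H](CCO[Si](c1ccccc1)(c2ccccc2)C(C)(C)C)CC(OC)OC | intermediate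
20 | tert-butyl{[(3R)-3-(2-methoxyethenyl)hexyl]oxy}diphenylsilane (E/Z mixture) | CCC[C@H](CCO[Si](c1ccccc1)(c2ccccc2)C(C)(C)C)C=COC | intermediate
21 | {[(3R)-3-(1,2-dibromo-2-methoxyethyl)hexyl]oxy}(tert-butyl)diphenylsilane (diastereomer mixture, not isolated) | CCC[C@H](CCO[Si](c1ccccc1)(c2ccccc2)C(C)(C)C)C(Br)C(Br)OC | intermediate
22 | {[(3R)-3-(1-bromo-2-methoxyethenyl)hexyl]oxy}(tert-butyl)diphenylsilane | CCC[C@H](CCO[Si](c1ccccc1)(c2ccccc2)C(C)(C)C)C(Br)=COC | intermediate
23 | tert-butyl{[(3R)-3-(methoxyethynyl)hexyl]oxy}diphenylsilane | CCC[C@H](CCO[Si](c1ccccc1)(c2ccccc2)C(C)(C)C)C#COC | intermediate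
24 | (2S,3S)-2,3-dimethyl-6-(2-oxoethenyl)-2,3-dihydro-4H-pyran-4-one (vinylketene, not isolated) | O=C=CC1=CC(=O)[C@@H](C)[C@H](C)O1 | intermediate
25 | 2-[(3R)-1-(tert-butyldiphenylsilyloxy)hexan-3-yl]-4-[(2S,3S)-2,3-dimethyl-4-oxo-3,4-dihydro-2H-pyran-6-yl]-3-methoxycyclobut-2-en-1-one (not isolated) | CCC[C@H](CCO[Si](c3ccccc3)(c4ccccc4)C(C)(C)C)C1=C(OC)C(C1=O)C2=CC(=O)[C@@H](C)[C@H](C)O2 | intermediate
26 | dienylketene: (2S,3S)-6-{(4R)-6-(tert-butyldiphenylsilyloxy)-2-methoxy-3-(oxomethylidene)-4-propylhex-1-en-1-yl}-2,3-dimethyl-2,3-dihydro-4H-pyran-4-one, ketene and pyranonyl groups cis (not isolated) | CCC[C@H](CCO[Si](c3ccccc3)(c4ccccc4)C(C)(C)C)C(=C=O)/C(OC)=C\C1=CC(=O)[C@@H](C)[C@H](C)O1 | intermediate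
27 | (2S,3S)-6-[(3R)-1-(tert-butyldiphenylsilyloxy)hexan-3-yl]-7-methoxy-2,3-dimethyl-2,3-dihydro-4H-chromene-4,5(4aH)-dione (not isolated) | CCC[C@H](CCO[Si](c3ccccc3)(c4ccccc4)C(C)(C)C)C1=C(OC)C=C2O[C@@H](C)[C@H](C)C(=O)C2C1=O | intermediate
28 | (2S,3S)-6-[(3R)-1-(tert-butyldiphenylsilyloxy)hexan-3-yl]-5-hydroxy-7-methoxy-2,3-dimethylchroman-4-one | CCC[C@H](CCO[Si](c3ccccc3)(c4ccccc4)C(C)(C)C)c1c(O)c2c(cc1OC)O[C@@H](C)[C@H](C)C2=O | intermediate
29 | (2S,3S)-6-[(3R)-1-(tert-butyldiphenylsilyloxy)hexan-3-yl]-5-hydroxy-8-iodo-7-methoxy-2,3-dimethylchroman-4-one | CCC[C@H](CCO[Si](c3ccccc3)(c4ccccc4)C(C)(C)C)c1c(O)c2c(c(I)c1OC)O[C@@H](C)[C@H](C)C2=O | intermediate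
30 | (2S,3S)-6-[(3R)-1-(tert-butyldiphenylsilyloxy)hexan-3-yl]-5-hydroxy-7-methoxy-2,3-dimethyl-8-(3-methylbut-2-en-1-yl)chroman-4-one | CCC[C@H](CCO[Si](c3ccccc3)(c4ccccc4)C(C)(C)C)c1c(O)c2c(c(CC=C(C)C)c1OC)O[C@@H](C)[C@H](C)C2=O | intermediate
31 | (2S,3S)-5-hydroxy-6-[(3R)-1-hydroxyhexan-3-yl]-7-methoxy-2,3-dimethyl-8-(3-methylbut-2-en-1-yl)chroman-4-one | CCC[C@H](CCO)c1c(O)c2c(c(CC=C(C)C)c1OC)O[C@@H](C)[C@H](C)C2=O | intermediate
32 | (3R)-3-[(2S,3S)-5-hydroxy-7-methoxy-2,3-dimethyl-8-(3-methylbut-2-en-1-yl)-4-oxochroman-6-yl]hexanal | CCC[C@H](CC=O)c1c(O)c2c(c(CC=C(C)C)c1OC)O[C@@H](C)[C@H](C)C2=O | intermediate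
33 | (3R)-3-[(2S,3S)-5-hydroxy-7-methoxy-2,3-dimethyl-8-(3-methylbut-2-en-1-yl)-4-oxochroman-6-yl]hexanoic acid | CCC[C@H](CC(=O)O)c1c(O)c2c(c(CC=C(C)C)c1OC)O[C@@H](C)[C@H](C)C2=O | target

**Step count and risks**

Total steps: 21. Longest linear sequence: 14 steps (13 → 33, steps 8–21); the ring B branch (steps 1–7) joins at step 16.

The three steps most likely to fail are steps 16, 15 and 18.

Step 16. What may go wrong: under irradiation the ring B enone may itself be excited and add to the ynol ether in a [2+2] photocycloaddition, or 23 may be lost by photodegradation before the ketene captures it. Fallback (ketene generation without light), setting out from 12 and returning at 28: a silver-benzoate-catalysed Wolff rearrangement in aqueous THF (PhCO2Ag, Et3N, THF/H2O, dark, rt) should trap ketene 24 with water to give 2-[(2S,3S)-2,3-dimethyl-4-oxo-3,4-dihydro-2H-pyran-6-yl]acetic acid F1, which is kept cold to avoid decarboxylation. Oxalyl chloride with catalytic DMF converts it into 2-[(2S,3S)-2,3-dimethyl-4-oxo-3,4-dihydro-2H-pyran-6-yl]acetyl chloride F2. Slow addition of Et3N to F2 and 23 in toluene at room temperature regenerates vinylketene 24 by dehydrochlorination, which should add to 23 to give 25; heating to 80–110 °C then carries 25 through 26 and 27 to 28.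

Step 15. What may go wrong: the amide base may remove the methine hydrogen next to the bromoalkene (loss of HBr toward the stereocentre, giving a methoxyallene and eroding the configuration), or the ynol ether may hydrate during isolation. Fallback (a silyl ynol ether made through an ester-derived ynolate, with no elimination next to the stereocentre), setting out from 17 and returning at 28: two rounds of enolate bromination (LiN(SiMe3)2, then BrCF2CF2Br, THF, −78 °C) give first methyl (3R)-2-bromo-3-[2-(tert-butyldiphenylsilyloxy)ethyl]hexanoate F3 and then methyl (3R)-2,2-dibromo-3-[2-(tert-butyldiphenylsilyloxy)ethyl]hexanoate F4. t-BuLi (4 equiv, THF, −78 → 0 °C) should effect double bromine–lithium exchange and loss of methoxide to give lithium ynolate F5, which is O-silylated with i-Pr3SiOTf to the silyloxyalkyne tert-butyl{[(3R)-3-({[tri(propan-2-yl)silyl]oxy}ethynyl)hexyl]oxy}diphenylsilane F6. Benzannulation of F6 with 12 under the conditions of step 16 should pass through silyloxy vinylcyclobutenone F7, silyloxy dienylketene F8 and silyloxy cyclohexadienone F9 to the 7-silyloxy chromanone F10. Buffered fluoride at low temperature (Bu4NF, AcOH, THF, −20 °C) removes the aryl silyl group in preference to the alkyl silyl ether and gives the 5,7-dihydroxy chromanone F11. Me3SiCHN2 in MeOH/toluene then methylates the non-chelated, more acidic C7 hydroxyl and leaves the hydrogen-bonded C5 hydroxyl, which gives 28.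

Step 18. What may go wrong: oxidative addition at the doubly ortho-substituted, electron-rich C8–I bond may be slow and be overtaken by proto-deiodination, or allyl transposition may deliver the 1,1-dimethylallyl isomer. Fallback (para-Claisen–Cope rearrangement, with no halide and no metal coupling), setting out from 28 and returning at 30: Mitsunobu etherification of the C5 hydroxyl with 3-methylbut-2-en-1-ol (PPh3, diisopropyl azodicarboxylate, THF) gives the 5-O-prenyl ether F12. Warming with tris(6,6,7,7,8,8,8-heptafluoro-2,2-dimethyloctane-3,5-dionato)europium, Eu(fod)3 (10 mol %, CHCl3, 60 °C), or thermolysis in PhNEt2, should trigger a [3,3] shift to a blocked ortho carbon, expected to give the C6 ortho-dienone F13. A Cope shift to C8, the only position from which the ring can rearomatise, then returns the linear prenyl group and the free C5 hydroxyl, that is 30.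

**Further compounds**

F1 | step 16 | 2-[(2S,3S)-2,3-dimethyl-4-oxo-3,4-dihydro-2H-pyran-6-yl]acetic acid | OC(=O)CC1=CC(=O)[C@@H](C)[C@H](C)O1
F2 | step 16 | 2-[(2S,3S)-2,3-dimethyl-4-oxo-3,4-dihydro-2H-pyran-6-yl]acetyl chloride | ClC(=O)CC1=CC(=O)[C@@H](C)[C@H](C)O1
F3 | step 15 | methyl (3R)-2-bromo-3-[2-(tert-butyldiphenylsilyloxy)ethyl]hexanoate (epimer mixture at C2) | CCC[C@H](CCO[Si](c1ccccc1)(c2ccccc2)C(C)(C)C)C(Br)C(=O)OC
F4 | step 15 | methyl (3R)-2,2-dibromo-3-[2-(tert-butyldiphenylsilyloxy)ethyl]hexanoate | CCC[C@H](CCO[Si](c1ccccc1)(c2ccccc2)C(C)(C)C)C(Br)(Br)C(=O)OC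
F5 | step 15 | lithium (3R)-3-[2-(tert-butyldiphenylsilyloxy)ethyl]hex-1-yn-1-olate | CCC[C@H](CCO[Si](c1ccccc1)(c2ccccc2)C(C)(C)C)C#C[O-].[Li+]
F6 | step 15 | tert-butyl{[(3R)-3-({[tri(propan-2-yl)silyl]oxy}ethynyl)hexyl]oxy}diphenylsilane | CCC[C@H](CCO[Si](c1ccccc1)(c2ccccc2)C(C)(C)C)C#CO[Si](C(C)C)(C(C)C)C(C)C
F7 | step 15 | 2-[(3R)-1-(tert-butyldiphenylsilyloxy)hexan-3-yl]-4-[(2S,3S)-2,3-dimethyl-4-oxo-3,4-dihydro-2H-pyran-6-yl]-3-{[tri(propan-2-yl)silyl]oxy}cyclobut-2-en-1-one | CCC[C@H](CCO[Si](c3ccccc3)(c4ccccc4)C(C)(C)C)C1=C(O[Si](C(C)C)(C(C)C)C(C)C)C(C1=O)C2=CC(=O)[C@@H](C)[C@H](C)O2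
F8 | step 15 | silyloxy dienylketene (analogue of 26 with tri(propan-2-yl)silyloxy in place of methoxy) | CCC[C@H](CCO[Si](c3ccccc3)(c4ccccc4)C(C)(C)C)C(=C=O)/C(O[Si](C(C)C)(C(C)C)C(C)C)=C\C1=CC(=O)[C@@H](C)[C@H](C)O1
F9 | step 15 | (2S,3S)-6-[(3R)-1-(tert-butyldiphenylsilyloxy)hexan-3-yl]-2,3-dimethyl-7-{[tri(propan-2-yl)silyl]oxy}-2,3-dihydro-4H-chromene-4,5(4aH)-dione | CCC[C@H](CCO[Si](c3ccccc3)(c4ccccc4)C(C)(C)C)C1=C(O[Si](C(C)C)(C(C)C)C(C)C)C=C2O[C@@H](C)[C@H](C)C(=O)C2C1=O
F10 | step 15 | (2S,3S)-6-[(3R)-1-(tert-butyldiphenylsilyloxy)hexan-3-yl]-5-hydroxy-2,3-dimethyl-7-{[tri(propan-2-yl)silyl]oxy}chroman-4-one | CCC[C@H](CCO[Si](c3ccccc3)(c4ccccc4)C(C)(C)C)c1c(O)c2c(cc1O[Si](C(C)C)(C(C)C)C(C)C)O[C@@H](C)[C@H](C)C2=O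
F11 | step 15 | (2S,3S)-6-[(3R)-1-(tert-butyldiphenylsilyloxy)hexan-3-yl]-5,7-dihydroxy-2,3-dimethylchroman-4-one | CCC[C@H](CCO[Si](c3ccccc3)(c4ccccc4)C(C)(C)C)c1c(O)c2c(cc1O)O[C@@H](C)[C@H](C)C2=O
F12 | step 18 | (2S,3S)-6-[(3R)-1-(tert-butyldiphenylsilyloxy)hexan-3-yl]-7-methoxy-2,3-dimethyl-5-[(3-methylbut-2-en-1-yl)oxy]chroman-4-one | CCC[C@H](CCO[Si](c3ccccc3)(c4ccccc4)C(C)(C)C)c1c(OCC=C(C)C)c2c(cc1OC)O[C@@H](C)[C@H](C)C2=O
F13 | step 18 | (2S,3S)-6-[(3R)-1-(tert-butyldiphenylsilyloxy)hexan-3-yl]-7-methoxy-2,3-dimethyl-6-(2-methylbut-3-en-2-yl)-2,3-dihydro-4H-chromene-4,5(6H)-dione | CCC[C@H](CCO[Si](c3ccccc3)(c4ccccc4)C(C)(C)C)C1(C(C)(C)C=C)C(OC)=CC2=C(C1=O)C(=O)[C@@H](C)[C@H](C)O2
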